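## Retrosynthetic overview

1. Plakortolide F ⇐ its O‑silyl 5‑bromo derivative (C5–Br → C5–H, ArO–Si → ArOH).
2. γ‑Lactone ring, formed second: the C4–O bond comes from bromolactonization of a racemic 1,2‑dioxene‑3‑acetic acid. A chiral catalyst lets only the (3S,6R)‑enantiomer close, and ring geometry forces the new C4–O bond cis to C3.
3. 1,2‑Dioxene ring, formed first: both C–O bonds come from [4+2] addition of singlet O2 to a (3E,5E)‑4,6‑dimethyl‑15‑arylpentadeca‑3,5‑dienoic acid. The E,E geometry puts the C3 arm and the C6 chain cis.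
4. Diene: the C4–C5 bond comes from Pd/Zn coupling of an (E)‑alkenylalane (carboalumination of an aryl‑undecyne) with (E)‑4‑iodopent‑3‑en‑1‑ol, then CH2OH → CO2H.
5. Aryl‑undecyne: protected 4‑hydroxyphenyl Grignard reagent plus undec‑10‑ynyl tosylate under copper catalysis.

Assumption: the presumed biosynthesis is read as [4+2] addition of O2 across the (3E,5E)‑diene of a polyketide acid, followed by closure of the carboxyl group onto C4 of the resulting 1,2‑dioxene.

Assumption: with one of the pair (DHQD)2PHAL and (DHQ)2PHAL, the enantiomer of the racemic dioxene acid that lactonizes faster is the (3S,6R) one; that catalyst is meant in step 7.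

Numbering: plakortolide numbering is used for all ring compounds (C1 lactone C=O, C2 CH2, C3 CH–O–O, C4 C(CH3)–O‑lactone, C5 CH2, C6 C(CH3)–O–O, C7–C15 nonyl chain, aryl on C15); it coincides with the IUPAC numbering of the open‑chain acid.

## Route

```
Step 1
Reactants: 1 undec-10-yn-1-ol
Product: 2 undec-10-yn-1-yl 4-methylbenzenesulfonate
Conditions: TsCl, Et3N, DMAP (cat.), CH2Cl2, 0 °C to rt
Reagents that add atoms: 4-toluenesulfonyl chloride, Cc1ccc(cc1)S(=O)(=O)Cl
Why: Sulfonylation of the primary alcohol (tosylate formation) gives the leaving group for the copper-catalysed coupling and creates no stereocentre.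

Step 2
Reactants: 3 (4-bromophenoxy)(tert-butyl)dimethylsilane; 2 undec-10-yn-1-yl 4-methylbenzenesulfonate
Product: 5 tert-butyldimethyl[4-(undec-10-yn-1-yl)phenoxy]silane, via arylmagnesium bromide 4 (not isolated)
Conditions: 3 (2.2 equiv), Mg, THF, 50 °C; then 2, Li2CuCl4 (3 mol%), THF, -20 °C to rt
Reagents that add atoms: none
Why: Copper-catalysed Grignard-alkyl tosylate cross-coupling (Kochi-type sp2-sp3 coupling) joins the protected phenol to the C9 chain, one equivalent of 4 being spent reversibly on the alkyne C-H, and no stereocentre is formed.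

Step 3
Reactants: 6 pent-3-yn-1-ol
Product: 8 (E)-4-iodopent-3-en-1-ol, via alkenylzirconocene chloride 7 (not isolated)
Conditions: Cp2Zr(H)Cl (2.5 equiv), THF, rt; then I2, THF, 0 °C
Reagents that add atoms: iodine, [I][I]
Why: Hydrozirconation-iodination: after the first equivalent of Cp2Zr(H)Cl has taken the O-H, syn addition of Zr-H puts zirconium on the methyl-bearing alkyne carbon and iodinolysis with retention fixes the E geometry of the future C3=C4 bond.

Step 4
Reactants: 5 tert-butyldimethyl[4-(undec-10-yn-1-yl)phenoxy]silane; 8 (E)-4-iodopent-3-en-1-ol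
Product: 11 (3E,5E)-15-[4-(tert-butyldimethylsilyloxy)phenyl]-4,6-dimethylpentadeca-3,5-dien-1-ol, via alkenylalane 9 (not isolated), via aluminium alkoxide 10 (not isolated)
Conditions: 5, AlMe3 (2.5 equiv), Cp2ZrCl2 (25 mol%), CH2Cl2, 0 °C to rt, then excess AlMe3 off in vacuo; 8, AlMe3 (1.0 equiv), THF, 0 °C; combined, Pd(PPh3)4 (5 mol%), ZnCl2 (0.5 equiv), THF, rt
Reagents that add atoms: trimethylaluminium, C[Al](C)C
Why: Zirconium-catalysed syn-carboalumination of the terminal alkyne (Negishi carboalumination) fixes the E geometry of the future C5=C6 bond, and the palladium/zinc-catalysed alkenyl-alkenyl cross-coupling (Negishi coupling) proceeds with retention at both carbons to give the 3E,5E-diene.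

Step 5
Reactants: 11 (3E,5E)-15-[4-(tert-butyldimethylsilyloxy)phenyl]-4,6-dimethylpentadeca-3,5-dien-1-ol
Product: 12 (3E,5E)-15-[4-(tert-butyldimethylsilyloxy)phenyl]-4,6-dimethylpentadeca-3,5-dienoic acid
Conditions: TEMPO (20 mol%), PhI(OAc)2 (2.2 equiv), MeCN/H2O 1:1, 0 °C to rt
Reagents that add atoms: water, O
Why: TEMPO/PhI(OAc)2 oxoammonium oxidation carries the primary alcohol through the aldehyde hydrate to the acid under near-neutral conditions, so the skipped diene is not drawn into conjugation and the aryl silyl ether stays.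

Step 6
Reactants: 12 (3E,5E)-15-[4-(tert-butyldimethylsilyloxy)phenyl]-4,6-dimethylpentadeca-3,5-dienoic acid
Product: 13 rac-2-[(3S,6R)-6-{9-[4-(tert-butyldimethylsilyloxy)phenyl]nonyl}-4,6-dimethyl-3,6-dihydro-1,2-dioxin-3-yl]acetic acid
Conditions: O2, tetraphenylporphyrin (1 mol%), white LED, CH2Cl2, -20 °C
Reagents that add atoms: dioxygen, O=O
Why: Singlet-oxygen [4+2] cycloaddition (dye-sensitised photooxygenation) is suprafacial on the s-cis 3E,5E-diene, so both C-O bonds form in one step and the two outside groups (acetic acid arm at C3, nonyl chain at C6) end up cis, giving the racemate with the relative configuration of the target.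

Step 7
Reactants: 13 rac-2-[(3S,6R)-6-{9-[4-(tert-butyldimethylsilyloxy)phenyl]nonyl}-4,6-dimethyl-3,6-dihydro-1,2-dioxin-3-yl]acetic acid
Product: 14 (3S,4R,5S,6R)-5-bromoplakortolide F tert-butyldimethylsilyl ether (cis-fused bromolactone; Br on C5 anti to the lactone oxygen on C4)
Conditions: (DHQD)2PHAL or (DHQ)2PHAL (10 mol%, pseudoenantiomer chosen for the configuration of 14), NBS (0.55 equiv), CHCl3/hexane 1:1, -40 °C, stopped at ca. 50% conversion; unreacted acid removed with aq. NaHCO3
Reagents that add atoms: N-bromosuccinimide, O=C1CCC(=O)N1Br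
Why: Proposed new method: kinetic resolution by catalyst-controlled bromolactonization, in which the carboxylate, ion-paired with the protonated bis-cinchona catalyst that also carries the Br+ donor, opens the bromonium ion at tertiary C4 (5-exo, Markovnikov), a closure that the ring geometry allows only on the face bearing the acetic acid arm, so that C4-O is set cis to C3-C2 and Br anti at C5 while the catalyst has to choose between the two enantiomers (each offers one productive alkene face) and converts the (3S,6R)-acid first; the closest known reaction type is the kinetic resolution of beta-substituted alkenoic acids and amides by cinchona-alkaloid-catalysed halocyclization.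

Step 8
Reactants: 14 (3S,4R,5S,6R)-5-bromoplakortolide F tert-butyldimethylsilyl ether
Product: 16 plakortolide F, via silyl ether 15 (not isolated)
Conditions: Bu3SnH (3 equiv, 0.5 M), Et3B (0.3 equiv), air, toluene, 0 °C; then TBAF, AcOH, THF, 0 °C
Reagents that add atoms: none
Why: Radical-chain debromination with Bu3SnH (the C5 radical is reduced much faster than it can attack the ring O-O bond, which the chair holds gauche and out of line) followed in the same flask by buffered fluoride cleavage of the aryl silyl ether leaves C3, C4 and C6 untouched and gives the target.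
```

## Compound list

```
1 | undec-10-yn-1-ol | C#CCCCCCCCCCO | starting material
2 | undec-10-yn-1-yl 4-methylbenzenesulfonate | C#CCCCCCCCCCOS(=O)(=O)c1ccc(C)cc1 | intermediate
3 | (4-bromophenoxy)(tert-butyl)dimethylsilane | CC(C)(C)[Si](C)(C)Oc1ccc(Br)cc1 | starting material
4 | {4-[(tert-butyldimethylsilyl)oxy]phenyl}magnesium bromide | CC(C)(C)[Si](C)(C)Oc1ccc([Mg]Br)cc1 | intermediate
5 | tert-butyldimethyl[4-(undec-10-yn-1-yl)phenoxy]silane | C#CCCCCCCCCCc1ccc(O[Si](C)(C)C(C)(C)C)cc1 | intermediate
6 | pent-3-yn-1-ol | CC#CCCO | starting material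
7 | [(E)-5-{[chlorobis(cyclopentadienyl)zirconio]oxy}pent-2-en-2-yl]chlorobis(cyclopentadienyl)zirconium | C/C(=C\CCO[Zr](Cl)(C1C=CC=C1)C1C=CC=C1)[Zr](Cl)(C1C=CC=C1)C1C=CC=C1 | intermediate
8 | (E)-4-iodopent-3-en-1-ol | OCC/C=C(\C)I | intermediate
9 | {(E)-11-[4-(tert-butyldimethylsilyloxy)phenyl]-2-methylundec-1-en-1-yl}dimethylalane | C[Al](C)/C=C(\C)CCCCCCCCCc1ccc(O[Si](C)(C)C(C)(C)C)cc1 | intermediate
10 | dimethylaluminium (E)-4-iodopent-3-en-1-olate | C[Al](C)OCC/C=C(\C)I | intermediate
11 | (3E,5E)-15-[4-(tert-butyldimethylsilyloxy)phenyl]-4,6-dimethylpentadeca-3,5-dien-1-ol | OCC/C=C(\C)/C=C(\C)CCCCCCCCCc1ccc(O[Si](C)(C)C(C)(C)C)cc1 | intermediate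
12 | (3E,5E)-15-[4-(tert-butyldimethylsilyloxy)phenyl]-4,6-dimethylpentadeca-3,5-dienoic acid | OC(=O)C/C=C(\C)/C=C(\C)CCCCCCCCCc1ccc(O[Si](C)(C)C(C)(C)C)cc1 | intermediate
13 | rac-2-[(3S,6R)-6-{9-[4-(tert-butyldimethylsilyloxy)phenyl]nonyl}-4,6-dimethyl-3,6-dihydro-1,2-dioxin-3-yl]acetic acid (racemate; acetic acid arm and nonyl chain cis; the enantiomer that goes on is drawn) | C[C@@]1(CCCCCCCCCc2ccc(O[Si](C)(C)C(C)(C)C)cc2)C=C(C)[C@H](CC(=O)O)OO1 | intermediate
14 | (3S,4R,5S,6R)-5-bromoplakortolide F tert-butyldimethylsilyl ether (cis-fused 1,2-dioxane/gamma-lactone; Br on C5 trans to the lactone oxygen on C4) | C[C@@]1(CCCCCCCCCc2ccc(O[Si](C)(C)C(C)(C)C)cc2)[C@@H](Br)[C@]2(C)OC(=O)C[C@@H]2OO1 | intermediate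
15 | (3S,4S,6R)-plakortolide F tert-butyldimethylsilyl ether | C[C@@]1(CCCCCCCCCc2ccc(O[Si](C)(C)C(C)(C)C)cc2)C[C@]2(C)OC(=O)C[C@@H]2OO1 | intermediate
16 | plakortolide F, (3S,4S,6R): cis-fused 1,2-dioxane/gamma-lactone with CH3 on C4 and C6 and the 9-(4-hydroxyphenyl)nonyl chain on C6 cis to the lactone oxygen | C[C@@]1(CCCCCCCCCc2ccc(O)cc2)C[C@]2(C)OC(=O)C[C@@H]2OO1 | target
```

## Step count and weak points

Total step count: 8. Longest linear sequence: 7 steps (1, 2, 4, 5, 6, 7, 8 from undec‑10‑yn‑1‑ol; step 3 supplies the coupling partner). Step 7 is a resolution, so its yield is capped at 50%.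

The three steps most likely to fail:

**Step 6 (photooxygenation).** Both trisubstituted alkenes carry allylic C–H bonds, so Schenck ene hydroperoxides can outrun the [4+2] adduct, and a stepwise pathway would erode the cis relationship. The fallback sets out from 12 and comes back at 13; it replaces singlet oxygen by an electron‑transfer oxygenation with ground‑state O2 that has no ene channel. 12 is esterified (TMSCHN2, MeOH/toluene) to methyl (3E,5E)‑15‑[4‑(tert‑butyldimethylsilyloxy)phenyl]‑4,6‑dimethylpentadeca‑3,5‑dienoate F1. F1 is treated with O2 and (4‑BrC6H4)3N·SbCl6 (5 mol%) in CH2Cl2 at −78 °C, a diene radical‑cation chain cycloaddition, to give rac‑methyl 2‑[(3S,6R)‑6‑{9‑[4‑(tert‑butyldimethylsilyloxy)phenyl]nonyl}‑4,6‑dimethyl‑3,6‑dihydro‑1,2‑dioxin‑3‑yl]acetate F2; the 3,6‑cis isomer is separated by chromatography if the trans isomer also forms. F2 is hydrolysed under neutral conditions (Me3SnOH, 1,2‑dichloroethane, 60 °C) to 13.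

**Step 7 (resolving bromolactonization).** The selectivity factor is unknown, the product's enantiomeric purity drops quickly past about 45% conversion, and the quinuclidine nitrogen could open the peroxide at C3–H (Kornblum–DeLaMare). The fallback sets out from 13 and comes back at 15; it uses covalent resolution in place of catalysis. 13 is coupled with (S)‑1‑phenylethylamine (EDC, HOBt, CH2Cl2), the two diastereomeric amides are separated by chromatography, and N‑[(S)‑1‑phenylethyl]‑2‑[(3S,6R)‑6‑{9‑[4‑(tert‑butyldimethylsilyloxy)phenyl]nonyl}‑4,6‑dimethyl‑3,6‑dihydro‑1,2‑dioxin‑3‑yl]acetamide F3 is kept. Iodolactonization of F3 (I2, NaHCO3, THF/H2O, 0 °C; the iminolactone first formed hydrolyses with loss of the amine) gives (3S,4R,5S,6R)‑5‑iodoplakortolide F tert‑butyldimethylsilyl ether F4. F4 is deiodinated under the stannane conditions of step 8 (Bu3SnH, Et3B, air, toluene, 0 °C) to 15.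

**Step 5 (oxidation).** The intermediate 3,5‑dienal is doubly activated at C2 and can slide into conjugation before it is oxidised further. The fallback sets out from 11 and comes back at 13; it inverts the order of oxidation and oxygenation. 11 is photooxygenated under the conditions of step 6 to rac‑2‑[(3S,6R)‑6‑{9‑[4‑(tert‑butyldimethylsilyloxy)phenyl]nonyl}‑4,6‑dimethyl‑3,6‑dihydro‑1,2‑dioxin‑3‑yl]ethan‑1‑ol F5. F5 is then oxidised with TEMPO/PhI(OAc)2 (MeCN/H2O) to 13; the aldehyde on the way no longer has a diene to conjugate with.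

```
Further compounds
F1 | step 6 | methyl (3E,5E)-15-[4-(tert-butyldimethylsilyloxy)phenyl]-4,6-dimethylpentadeca-3,5-dienoate | COC(=O)C/C=C(\C)/C=C(\C)CCCCCCCCCc1ccc(O[Si](C)(C)C(C)(C)C)cc1
F2 | step 6 | rac-methyl 2-[(3S,6R)-6-{9-[4-(tert-butyldimethylsilyloxy)phenyl]nonyl}-4,6-dimethyl-3,6-dihydro-1,2-dioxin-3-yl]acetate | C[C@@]1(CCCCCCCCCc2ccc(O[Si](C)(C)C(C)(C)C)cc2)C=C(C)[C@H](CC(=O)OC)OO1
F3 | step 7 | N-[(S)-1-phenylethyl]-2-[(3S,6R)-6-{9-[4-(tert-butyldimethylsilyloxy)phenyl]nonyl}-4,6-dimethyl-3,6-dihydro-1,2-dioxin-3-yl]acetamide | C[C@@]1(CCCCCCCCCc2ccc(O[Si](C)(C)C(C)(C)C)cc2)C=C(C)[C@H](CC(=O)N[C@@H](C)c2ccccc2)OO1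
F4 | step 7 | (3S,4R,5S,6R)-5-iodoplakortolide F tert-butyldimethylsilyl ether | C[C@@]1(CCCCCCCCCc2ccc(O[Si](C)(C)C(C)(C)C)cc2)[C@@H]([I])[C@]2(C)OC(=O)C[C@@H]2OO1
F5 | step 5 | rac-2-[(3S,6R)-6-{9-[4-(tert-butyldimethylsilyloxy)phenyl]nonyl}-4,6-dimethyl-3,6-dihydro-1,2-dioxin-3-yl]ethan-1-ol | C[C@@]1(CCCCCCCCCc2ccc(O[Si](C)(C)C(C)(C)C)cc2)C=C(C)[C@H](CCO)OO1
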